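**Plan**

- Retrosynthesis (benzofuran numbering: O1, C2, C3, C3a, C4–C7, C7a): the two C–CH3 bonds of the carbinol are cut first (back to a C2 methyl ester), then O1–C2 and C2–C3 of the dihydrofuran together, then C3–C3a, the MOM acetal, C5–prenyl and the C7–acyl bond.
- Enabling feature: C3 is a bare benzylic CH2 on C3a, and C3a is the neighbour of the oxygen-bearing C7a. The unit C3–C3a–C7a–O1 is therefore a hidden ortho-quinone methide, and the furan ring needs only the single carbon C2 to be complete.
- Forward: phloroglucinol is C-acylated, C-prenylated, MOM-protected at the oxygen para to the ketone and aminomethylated at the last ring CH. The quaternised amine releases the methide, which takes up C2 from a chiral sulfonium ylide in a [4+1] annulation that closes the dihydrofuran, the only ring made in the route.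
- The C2 ester is then converted into the dimethylcarbinol and the MOM group is removed.
- Stereochemistry: the one stereocentre, C2 (S), is set in the annulation by the twofold-symmetric trans-2,5-dimethylthiolane, made from enantiopure hexane-2,5-diol, and is not touched afterwards.

Key step: step 9

Assumption: one sulfide enantiomer is taken to deliver the (2S)-ester; which one has to be checked on the first run, and either is available from the corresponding hexane-2,5-diol in the same steps.

**Route**

Step 1
Reactants: 1 phloroglucinol; 2 3-(4-methoxyphenyl)propanoic acid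
Product: 3 3-(4-methoxyphenyl)-1-(2,4,6-trihydroxyphenyl)propan-1-one
Conditions: BF3·OEt2 (neat), 85 °C; then aq NaOAc
Reagents that add atoms: none
Why: Friedel–Crafts C-acylation of the highly nucleophilic, threefold-symmetric phloroglucinol by the BF3-activated acid is a standard entry to 2,4,6-trihydroxydihydrochalcones, and the chelated monoketone is deactivated towards a second acylation.

Step 2
Reactants: 3 3-(4-methoxyphenyl)-1-(2,4,6-trihydroxyphenyl)propan-1-one; 4 1-bromo-3-methylbut-2-ene
Product: 5 3-(4-methoxyphenyl)-1-[2,4,6-trihydroxy-3-(3-methylbut-2-enyl)phenyl]propan-1-one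
Conditions: 4 (1.0 equiv), 10% aq KOH, 0 °C; then dilute HCl
Reagents that add atoms: none
Why: Base-mediated C-prenylation of the ambident phloroglucinol phenoxide in water is the usual way to nuclear-prenylated acylphloroglucinols, the two free ring positions of 3 are equivalent, and one equivalent of bromide at low temperature should limit double alkylation.

Step 3
Reactants: 5 3-(4-methoxyphenyl)-1-[2,4,6-trihydroxy-3-(3-methylbut-2-enyl)phenyl]propan-1-one
Product: 6 1-[2,6-dihydroxy-4-(methoxymethoxy)-3-(3-methylbut-2-enyl)phenyl]-3-(4-methoxyphenyl)propan-1-one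
Conditions: MOMCl (1.05 equiv), i-Pr2NEt (1.1 equiv), CH2Cl2, 0 °C
Reagents that add atoms: chloromethyl methyl ether, COCCl
Why: Williamson-type O-alkylation with one equivalent of MOMCl should take place at the hydroxyl para to the ketone, which is the most acidic and the only one that cannot be tied up in the hydrogen-bonded chelate, as in the usual selective 4-O-alkylation of 2,4,6-trihydroxyaryl ketones.

Step 4
Reactants: 6 1-[2,6-dihydroxy-4-(methoxymethoxy)-3-(3-methylbut-2-enyl)phenyl]-3-(4-methoxyphenyl)propan-1-one
Product: 7 1-[3-(dimethylaminomethyl)-2,6-dihydroxy-4-(methoxymethoxy)-5-(3-methylbut-2-enyl)phenyl]-3-(4-methoxyphenyl)propan-1-one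
Conditions: CH2(NMe2)2 (1.5 equiv), EtOH, 0 °C → rt
Reagents that add atoms: bis(dimethylamino)methane, CN(C)CN(C)C
Why: The phenolic Mannich reaction (aromatic substitution by the iminium ion released from the aminal) can occur only at the single remaining ring CH, which is activated by an ortho and a para hydroxyl.

Step 5
Reactants: 7 1-[3-(dimethylaminomethyl)-2,6-dihydroxy-4-(methoxymethoxy)-5-(3-methylbut-2-enyl)phenyl]-3-(4-methoxyphenyl)propan-1-one
Product: 8 [2,4-dihydroxy-6-(methoxymethoxy)-3-[3-(4-methoxyphenyl)propanoyl]-5-(3-methylbut-2-enyl)phenyl]methyl-trimethylazanium iodide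
Conditions: MeI (5 equiv), CH2Cl2/Et2O, 0 °C → rt, dark; evaporation of excess MeI
Reagents that add atoms: iodomethane, CI
Why: Menshutkin N-methylation in a non-polar solvent without base should quaternise the amine while the hydrogen-bonded phenols stay untouched, which turns the amine into a leaving group that departs at low temperature in the next step.

Step 6
Reactants: 9 enantiopure hexane-2,5-diol
Product: 10 enantiopure hexane-2,5-diyl dimethanesulfonate
Conditions: MsCl (2.4 equiv), Et3N (3 equiv), CH2Cl2, −20 → 0 °C
Reagents that add atoms: methanesulfonyl chloride, CS(=O)(=O)Cl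
Why: Sulfonylation of the secondary alcohols (mesylate formation) takes place at oxygen and so leaves both stereocentres unchanged.

Step 7
Reactants: 10 enantiopure hexane-2,5-diyl dimethanesulfonate
Product: 11 trans-2,5-dimethylthiolane
Conditions: Na2S·9H2O (1.2 equiv), DMSO, rt → 40 °C; pentane extraction, distillation
Reagents that add atoms: sodium sulfide (as Na2S·9H2O), [Na+].[Na+].[S-2]
Why: Double SN2 displacement by sulfide (thioether formation, the second event a 5-exo-tet closure) inverts both centres and so gives the twofold-symmetric trans-thiolane.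

Step 8
Reactants: 11 trans-2,5-dimethylthiolane; 12 methyl bromoacetate
Product: 13 1-(2-methoxy-2-oxoethyl)-trans-2,5-dimethylthiolan-1-ium bromide
Conditions: acetone, rt, 48 h; filtration of the salt
Reagents that add atoms: none
Why: S-Alkylation of the thioether by the α-bromo ester (sulfonium salt formation) is a simple SN2 process, and the twofold symmetry of the thiolane means that sulfur does not become a stereocentre.

Step 9
Reactants: 8 [2,4-dihydroxy-6-(methoxymethoxy)-3-[3-(4-methoxyphenyl)propanoyl]-5-(3-methylbut-2-enyl)phenyl]methyl-trimethylazanium iodide; 13 1-(2-methoxy-2-oxoethyl)-trans-2,5-dimethylthiolan-1-ium bromide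
Product: 17 methyl (2S)-6-hydroxy-4-(methoxymethoxy)-7-[3-(4-methoxyphenyl)propanoyl]-5-(3-methylbut-2-enyl)-2,3-dihydro-1-benzofuran-2-carboxylate, via sulfonium ylide 14 (not isolated), via ortho-quinone methide 15 (not isolated), via sulfonium betaine 16 (not isolated)
Conditions: 13 (1.5 equiv; enantiomer chosen for (2S)-17), Cs2CO3 (3 equiv), CH2Cl2/MeCN, −20 → 0 °C, slow addition of 8
Reagents that add atoms: none
Why: Cs2CO3 converts 13 into the ester-stabilised ylide 14 and deprotonates a phenol of 8, whose phenoxide expels trimethylamine by 1,4-elimination to give the ortho-quinone methide 15 (C7a=O, C3a=C3H2; the para-quinone methide through the C6 oxygen is only a tautomer and leads to the same adduct); conjugate addition of the ylide carbon to C3 restores the arene as betaine 16, and the C7a phenoxide then displaces the thiolane at C2 by SN2 in a 5-exo-tet closure of the dihydrofuran ring. The closest known reaction type is the formal [4+1] annulation of ortho-quinone methides generated in situ with sulfonium ylides, including variants with chiral sulfides. The C2 centre of 16 is flanked by sulfonium and ester and should epimerise under the basic conditions, so the trans-thiolane controls the C2 configuration in the inverting ring closure under Curtin–Hammett conditions. The step needs closure by one oxygen only, and this is secured by the MOM ether at the C4 oxygen and by the para position of the C6 hydroxyl, which leave O1 as the only oxygen able to reach C2. Chemoselectivity rests on the stabilised ylide, which should ignore the hindered, chelated ketone and the prenyl alkene, and on slow addition of 8, which keeps the methide concentration low against self-condensation.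

Step 10
Reactants: 17 methyl (2S)-6-hydroxy-4-(methoxymethoxy)-7-[3-(4-methoxyphenyl)propanoyl]-5-(3-methylbut-2-enyl)-2,3-dihydro-1-benzofuran-2-carboxylate
Product: 18 1-[(2S)-6-hydroxy-2-(2-hydroxypropan-2-yl)-4-(methoxymethoxy)-5-(3-methylbut-2-enyl)-2,3-dihydro-1-benzofuran-7-yl]-3-(4-methoxyphenyl)propan-1-one
Conditions: MeMgBr (4 equiv), THF, −40 → 0 °C; then aq NH4Cl
Reagents that add atoms: methylmagnesium bromide, C[Mg]Br
Why: Double Grignard addition to the ester, which is activated by chelation of magnesium to the α-oxygen, should outrun attack at the ketone because the first equivalent turns the C6 phenol into a magnesium phenoxide chelate that makes the doubly ortho-substituted ketone a vinylogous carboxylate, and C2 keeps its configuration since addition is faster than enolisation at low temperature.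

Step 11
Reactants: 18 1-[(2S)-6-hydroxy-2-(2-hydroxypropan-2-yl)-4-(methoxymethoxy)-5-(3-methylbut-2-enyl)-2,3-dihydro-1-benzofuran-7-yl]-3-(4-methoxyphenyl)propan-1-one
Product: 19 1-[(2S)-4,6-dihydroxy-2-(2-hydroxypropan-2-yl)-5-(3-methylbut-2-enyl)-2,3-dihydro-1-benzofuran-7-yl]-3-(4-methoxyphenyl)propan-1-one
Conditions: HCl (1.25 M in MeOH), MeOH, 0 °C → rt; then aq NaHCO3
Reagents that add atoms: none
Why: Acid-catalysed transacetalisation of the aryl MOM ether in methanol (acetal cleavage) proceeds at room temperature, where a prenyl group next to free phenols and the tertiary alcohol should persist, and it does not involve C2.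

**Compound list**

1 | phloroglucinol | Oc1cc(O)cc(O)c1 | starting material
2 | 3-(4-methoxyphenyl)propanoic acid | COc1ccc(CCC(=O)O)cc1 | starting material
3 | 3-(4-methoxyphenyl)-1-(2,4,6-trihydroxyphenyl)propan-1-one | COc1ccc(CCC(=O)c2c(O)cc(O)cc2O)cc1 | intermediate
4 | 1-bromo-3-methylbut-2-ene | CC(C)=CCBr | starting material
5 | 3-(4-methoxyphenyl)-1-[2,4,6-trihydroxy-3-(3-methylbut-2-enyl)phenyl]propan-1-one | COc1ccc(CCC(=O)c2c(O)cc(O)c(CC=C(C)C)c2O)cc1 | intermediate
6 | 1-[2,6-dihydroxy-4-(methoxymethoxy)-3-(3-methylbut-2-enyl)phenyl]-3-(4-methoxyphenyl)propan-1-one | COc1ccc(CCC(=O)c2c(O)cc(OCOC)c(CC=C(C)C)c2O)cc1 | intermediate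
7 | 1-[3-(dimethylaminomethyl)-2,6-dihydroxy-4-(methoxymethoxy)-5-(3-methylbut-2-enyl)phenyl]-3-(4-methoxyphenyl)propan-1-one | COc1ccc(CCC(=O)c2c(O)c(CC=C(C)C)c(OCOC)c(CN(C)C)c2O)cc1 | intermediate
8 | [2,4-dihydroxy-6-(methoxymethoxy)-3-[3-(4-methoxyphenyl)propanoyl]-5-(3-methylbut-2-enyl)phenyl]methyl-trimethylazanium iodide | COc1ccc(CCC(=O)c2c(O)c(CC=C(C)C)c(OCOC)c(C[N+](C)(C)C)c2O)cc1.[I-] | intermediate
9 | enantiopure hexane-2,5-diol (hand of 9–11, 13, 14 and 16 not drawn) | CC(O)CCC(C)O | starting material
10 | enantiopure hexane-2,5-diyl dimethanesulfonate | CC(OS(C)(=O)=O)CCC(C)OS(C)(=O)=O | intermediate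
11 | trans-2,5-dimethylthiolane | CC1CCC(C)S1 | intermediate
12 | methyl bromoacetate | COC(=O)CBr | starting material
13 | 1-(2-methoxy-2-oxoethyl)-trans-2,5-dimethylthiolan-1-ium bromide | CC1CCC(C)[S+]1CC(=O)OC.[Br-] | intermediate
14 | sulfonium ylide: (trans-2,5-dimethylthiolan-1-ium-1-yl)(methoxycarbonyl)methanide | CC1CCC(C)[S+]1[CH-]C(=O)OC | intermediate
15 | ortho-quinone methide: 3-hydroxy-5-(methoxymethoxy)-2-[3-(4-methoxyphenyl)propanoyl]-4-(3-methylbut-2-enyl)-6-methylidenecyclohexa-2,4-dien-1-one | C=C1C(OCOC)=C(CC=C(C)C)C(O)=C(C(=O)CCc2ccc(OC)cc2)C1=O | intermediate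
16 | sulfonium betaine: 2-[2-(trans-2,5-dimethylthiolan-1-ium-1-yl)-3-methoxy-3-oxopropyl]-5-hydroxy-3-(methoxymethoxy)-6-[3-(4-methoxyphenyl)propanoyl]-4-(3-methylbut-2-enyl)phenolate (configuration at the sulfonium-bearing carbon not fixed) | CC1CCC(C)[S+]1C(Cc1c([O-])c(C(=O)CCc2ccc(OC)cc2)c(O)c(CC=C(C)C)c1OCOC)C(=O)OC | intermediate
17 | methyl (2S)-6-hydroxy-4-(methoxymethoxy)-7-[3-(4-methoxyphenyl)propanoyl]-5-(3-methylbut-2-enyl)-2,3-dihydro-1-benzofuran-2-carboxylate | COc1ccc(CCC(=O)c2c(O)c(CC=C(C)C)c(OCOC)c3c2O[C@H](C(=O)OC)C3)cc1 | intermediate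
18 | 1-[(2S)-6-hydroxy-2-(2-hydroxypropan-2-yl)-4-(methoxymethoxy)-5-(3-methylbut-2-enyl)-2,3-dihydro-1-benzofuran-7-yl]-3-(4-methoxyphenyl)propan-1-one | COc1ccc(CCC(=O)c2c(O)c(CC=C(C)C)c(OCOC)c3c2O[C@H](C(C)(C)O)C3)cc1 | intermediate
19 | 1-[(2S)-4,6-dihydroxy-2-(2-hydroxypropan-2-yl)-5-(3-methylbut-2-enyl)-2,3-dihydro-1-benzofuran-7-yl]-3-(4-methoxyphenyl)propan-1-one | COc1ccc(CCC(=O)c2c(O)c(CC=C(C)C)c(O)c3c2O[C@H](C(C)(C)O)C3)cc1 | target

**Step count**

Total: 11 steps. Longest linear sequence: 8 steps (steps 1–5 and 9–11 from phloroglucinol). The sulfonium salt comes from a 3-step side branch (steps 6–8) that joins at step 9.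

**Steps most likely to fail, with fallbacks**

Step 9. Three things may go wrong here.
- The two epimeric betaines may be discriminated only weakly in the ring-closing displacement, so that the ester forms with low enantiomeric purity.
- The product ester may epimerise at C2 under the carbonate base.
- The methide may be lost to self-condensation, or the phenoxides may be O-alkylated by the sulfonium salt.

The fallback gives up reagent control and resolves instead. It sets out from 8 and 12. Dimethyl sulfide is alkylated with 12 (acetone, rt) to (2-methoxy-2-oxoethyl)dimethylsulfonium bromide F1. With Cs2CO3 in CH2Cl2 this gives the achiral ylide dimethylsulfonium (methoxycarbonyl)methanide F2, which adds to the methide 15 released from 8. The racemic dimethylsulfonium betaine F3 closes to racemic methyl 6-hydroxy-4-(methoxymethoxy)-7-[3-(4-methoxyphenyl)propanoyl]-5-(3-methylbut-2-enyl)-2,3-dihydro-1-benzofuran-2-carboxylate F4. This is separated by preparative chromatography on a chiral stationary phase; the (2S)-enantiomer is 17, where the route is rejoined. The (2R)-ester F5 is set aside and can be epimerised with DBU back to F4 for another pass.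

Step 10. The Grignard reagent may also add to the aryl ketone if the phenoxide chelate does not deactivate it enough, or the intermediate methyl ketone may enolise and erode the C2 configuration. The fallback masks the ketone before the addition. It sets out from 17. TMSOTf and Et3N in CH2Cl2 at −78 → 0 °C should give the aryl silyl ether and silyl enol ether, methyl (2S)-4-(methoxymethoxy)-5-(3-methylbut-2-enyl)-6-(trimethylsilyloxy)-7-[3-(4-methoxyphenyl)-1-(trimethylsilyloxy)prop-1-enyl]-2,3-dihydro-1-benzofuran-2-carboxylate F6. MeMgBr in THF at 0 °C then meets the ester as the only carbonyl group and gives the bis-silylated carbinol 2-[(2S)-4-(methoxymethoxy)-5-(3-methylbut-2-enyl)-6-(trimethylsilyloxy)-7-[3-(4-methoxyphenyl)-1-(trimethylsilyloxy)prop-1-enyl]-2,3-dihydro-1-benzofuran-2-yl]propan-2-ol F7. Work-up with aqueous citric acid in THF hydrolyses both silyl groups without touching the MOM ether, and the route is rejoined at 18.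

Step 3. Site selectivity among the three hydroxyls of 5 may be poor, with etherification at the hydroxyl ortho to the ketone or double protection. The fallback decides the regiochemistry on a symmetric substrate by changing the order of events. It sets out from 3. MOMCl (1.05 equiv) and i-Pr2NEt in CH2Cl2 at 0 °C give 1-[2,6-dihydroxy-4-(methoxymethoxy)phenyl]-3-(4-methoxyphenyl)propan-1-one F8, in which the two remaining hydroxyls and the two ring CH positions are equivalent. C-prenylation of F8 with 4 in 10% aq KOH at 0 °C can then give only one nuclear monoprenyl compound, and the route is rejoined at 6.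

Further compounds
F1 | step 9 | (2-methoxy-2-oxoethyl)dimethylsulfonium bromide | C[S+](C)CC(=O)OC.[Br-]
F2 | step 9 | dimethylsulfonium (methoxycarbonyl)methanide | C[S+](C)[CH-]C(=O)OC
F3 | step 9 | racemic 2-[2-(dimethylsulfonio)-3-methoxy-3-oxopropyl]-5-hydroxy-3-(methoxymethoxy)-6-[3-(4-methoxyphenyl)propanoyl]-4-(3-methylbut-2-enyl)phenolate | C[S+](C)C(Cc1c([O-])c(C(=O)CCc2ccc(OC)cc2)c(O)c(CC=C(C)C)c1OCOC)C(=O)OC
F4 | step 9 | racemic methyl 6-hydroxy-4-(methoxymethoxy)-7-[3-(4-methoxyphenyl)propanoyl]-5-(3-methylbut-2-enyl)-2,3-dihydro-1-benzofuran-2-carboxylate | COc1ccc(CCC(=O)c2c(O)c(CC=C(C)C)c(OCOC)c3c2OC(C(=O)OC)C3)cc1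
F5 | step 9 | methyl (2R)-6-hydroxy-4-(methoxymethoxy)-7-[3-(4-methoxyphenyl)propanoyl]-5-(3-methylbut-2-enyl)-2,3-dihydro-1-benzofuran-2-carboxylate | COc1ccc(CCC(=O)c2c(O)c(CC=C(C)C)c(OCOC)c3c2O[C@@H](C(=O)OC)C3)cc1
F6 | step 10 | methyl (2S)-4-(methoxymethoxy)-5-(3-methylbut-2-enyl)-6-(trimethylsilyloxy)-7-[3-(4-methoxyphenyl)-1-(trimethylsilyloxy)prop-1-enyl]-2,3-dihydro-1-benzofuran-2-carboxylate | COc1ccc(CC=C(O[Si](C)(C)C)c2c(O[Si](C)(C)C)c(CC=C(C)C)c(OCOC)c3c2O[C@H](C(=O)OC)C3)cc1
F7 | step 10 | 2-[(2S)-4-(methoxymethoxy)-5-(3-methylbut-2-enyl)-6-(trimethylsilyloxy)-7-[3-(4-methoxyphenyl)-1-(trimethylsilyloxy)prop-1-enyl]-2,3-dihydro-1-benzofuran-2-yl]propan-2-ol | COc1ccc(CC=C(O[Si](C)(C)C)c2c(O[Si](C)(C)C)c(CC=C(C)C)c(OCOC)c3c2O[C@H](C(C)(C)O)C3)cc1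
F8 | step 3 | 1-[2,6-dihydroxy-4-(methoxymethoxy)phenyl]-3-(4-methoxyphenyl)propan-1-one | COc1ccc(CCC(=O)c2c(O)cc(OCOC)cc2O)cc1
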